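**Numbering used throughout:** 1 methoxyeugenol, 2 and 3 aluminium intermediates, 4 the catechol, 5 its diacetate, 6 stearic acid, 7 the (E)-cinnamyl stearate, 8 its saturated counterpart, 9 the target.

## Analysis of the target

Target 9 is 3-(3,4-dihydroxy-5-methoxyphenyl)propyl octadecanoate. It has one benzene ring (ring A) with a saturated chain Cα–Cβ–Cγ at C1, free hydroxyls at C3 and C4, and a methoxy group at C5; Cγ is bound to the ester oxygen of an unbranched C18 acyl group. There is no stereocentre and no second ring, so the problem is chemoselectivity and oxidation level, not stereocontrol. The fragile part is the 3-methoxycatechol: it is very electron-rich, autoxidises to the ortho-quinone (fastest as its anion), and once oxidised it can tautomerise through Cα–H to a quinone methide. The ester is an ordinary primary alkyl ester, but it has to be placed on the one aliphatic oxygen and stay there while two phenols are set free next to it. The difficulty is therefore to tell apart three ring oxygens (one methylated, two free) and three hydroxyls (one acylated, two free) in few steps. The strategy rests on the Cγ–O bond: one oxidation level lower, Cα–Cβ–Cγ is the allyl group of methoxyeugenol 1, which already holds all nine skeletal carbons and all three ring oxygens. Because 1 is symmetric about its C1–C4 axis, removal of either methyl group gives the same catechol, and the ester oxygen can then be written onto Cγ by C–H oxidation with stearic acid 6, without the primary alcohol ever being made.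

## Retrosynthetic reasoning

**9 back to 8.** The two aryl O–acetyl bonds are formed last in the retrosynthetic sense, so the catechol is unmasked in the final step. This is chosen because the free catechol is the least robust function and should see no oxidant, metal or base-mediated step. The forward reaction has to cleave two aryl esters while leaving the alkyl ester of Cγ intact; it relies on aryloxide being a much better leaving group than alkoxide towards a nitrogen nucleophile.

**8 back to 7.** A double bond is introduced between Cα and Cβ. This turns the saturated ester into an allylic ester conjugated with ring A, which is the retron of an allylic oxidation. The forward step must add two hydrogens to a styrene-type alkene that sits next to an allylic C–O bond, without hydrogenolysing that bond; a metal-free, concerted hydrogen transfer meets this need.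

**7 back to 5 and 6.** The Cγ–O bond is cut, not the acyl–O bond. Cutting at the acyl carbon would require the free primary alcohol, reached from the allyl group by an anti-Markovnikov hydration under alkaline oxidative conditions that an oxygen-rich arene tolerates poorly, and would then require acylation of that alcohol in competition with phenols. Cutting at Cγ instead gives the hydrocarbon chain of 5 and the unmodified acid 6. The forward reaction must cleave the doubly activated Cα–H bond, deliver the carboxylate to the terminal carbon and not to the benzylic one, give the E alkene, and do this without the oxidant touching ring A.

**5 back to 4.** The two acetyl groups are removed. Acetates are chosen because they lower the electron density of ring A, cannot be oxidised by a quinone, and are the one protecting group that the final step can remove while an alkyl ester stays.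

**4 back to 1.** One O–CH3 bond is re-formed on paper. In the forward direction a single methyl group of 1 is removed. The symmetry of 1 removes any regiochemical question, so the only requirement is to stop after the first cleavage, which chelation of an aluminium Lewis acid between the phenolic oxygen and one neighbouring methoxy oxygen should achieve.

## Alternatives that were turned down

**Alternative 1: nickel reductive aryl–alkyl coupling (C1–Cα bond).**
- Disconnection and key step: the aryl bromide 1,2-bis(benzyloxy)-5-bromo-3-methoxybenzene A1 and 3-bromopropyl stearate A2 would be joined with NiBr2(dme), 4,4'-di-tert-butyl-2,2'-bipyridine and zinc powder to give 3-[3,4-bis(benzyloxy)-5-methoxyphenyl]propyl stearate A3. Hydrogenolysis of the benzyl ethers would then give 9.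
- For it: the route is convergent, and the ester is made on a simple bromo alcohol where no phenol competes. The endgame is a neutral hydrogenolysis with no alkene to reduce and no discrimination between two kinds of ester. On the endgame this alternative is stronger than the chosen route.
- Against it: A1 carries three oxygen donors, and oxidative addition of such an electron-rich aryl bromide to zerovalent nickel is slow. Homocoupling and reduction of A2 then take over. A1 also has to be assembled with its 1,2,3,5-pattern in several steps, whereas 1 is bought with every carbon and ring oxygen in place.
- Comparison: the overall step count would be similar. The chosen route offers a sequence with no C–C bond formation and no stoichiometric metal reductant.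

**Alternative 2: biomimetic ortho-hydroxylation (ring C3–O bond).**
- Disconnection and key step: 3-(4-hydroxy-3-methoxyphenyl)propyl stearate A4 would be oxygenated with O2, [Cu(CH3CN)4]PF6 and N,N'-di-tert-butylethylenediamine at the C–H ortho to the phenol, giving the ortho-quinone 3-(5-methoxy-3,4-dioxocyclohexa-1,5-dien-1-yl)propyl stearate A5. Reduction would then give 9.
- For it: it needs no protecting group and is the shortest sequence on paper. On step economy it is stronger than the chosen route.
- Against it: A5 is an unhindered, electrophilic ortho-quinone formed in the presence of its own precursor. Conjugate addition of A4 to A5, radical coupling of the electron-rich phenol A4, condensation with the diamine ligand and tautomerisation through Cα–H all compete. Nothing in the structure steers between these paths.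
- Comparison: the chosen route gives up two steps but keeps ring A at the arene oxidation level throughout, with its oxygen pattern fixed by the starting material.

**Alternative 3: cross-metathesis (Cα=Cβ bond).**
- Disconnection and key step: the bis-silyl styrene 3,4-bis(tert-butyldimethylsilyloxy)-5-methoxystyrene A6 and allyl stearate A7 would be joined by the second-generation Grubbs catalyst RuCl2(H2IMes)(PCy3)(=CHPh) to give (E)-3-[3,4-bis(tert-butyldimethylsilyloxy)-5-methoxyphenyl]allyl stearate A8, the silyl counterpart of 7. Reduction and desilylation would follow.
- For it: styrene–allyl ester metathesis is predictable and E-selective, and silyl ethers can be removed with fluoride or mild acid that an alkyl ester ignores. On reliability of the bond-forming step and on orthogonality of the deprotection it is stronger.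
- Against it: A8 is a cinnamyl ester like 7, so the hydrogenolysis-free reduction is still needed and nothing is saved there. A6 has to be made from an aromatic aldehyde by silylation and methylenation. The metathesis also gives homodimers of A6 and A7 beside A8.
- Comparison: it makes a C=C bond that the C9 skeleton of 1 already contains at a lower oxidation level, and it costs at least one more step. The chosen route accepts a harder key step in exchange for a shorter sequence that makes no carbon–carbon bond.

Key step: step 3

Remark on the chemistry: the aluminium species 2 and 3 are drawn as monomers without their pyridine ligands; the E alkene of 7 is the only stereochemical element of the route and is removed in step 4.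

## Route

Step 1
Reactants: 1 methoxyeugenol (4-allyl-2,6-dimethoxyphenol)
Product: 4 5-allyl-3-methoxybenzene-1,2-diol, via dichloroaluminium phenoxide 2 (not isolated), via chloroaluminium catecholate 3 (not isolated)
Conditions: AlCl3 (1.1 equiv), pyridine (4.5 equiv), CH2Cl2, reflux, 24 h; then cold 2 M HCl, under argon
Reagents that add atoms: aluminium trichloride, Cl[Al](Cl)Cl (its atoms appear only in 2 and 3 and are removed in the acidic work-up)
Why: Chelation-directed cleavage of an ortho-hydroxyaryl methyl ether (AlCl3/pyridine demethylation): the phenol gives phenoxide 2, whose aluminium binds one flanking methoxy oxygen and activates that O–CH3 bond for attack by chloride. Once the five-membered catecholate 3 has formed the metal is tied up, so the second methoxy group should stay; pyridine keeps the medium free of HCl, which should spare the allyl group.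

Step 2
Reactants: 4 5-allyl-3-methoxybenzene-1,2-diol
Product: 5 5-allyl-3-methoxy-1,2-phenylene diacetate
Conditions: Ac2O (3 equiv), pyridine, DMAP (5 mol %), CH2Cl2, 0 °C to rt
Reagents that add atoms: acetic anhydride, CC(=O)OC(C)=O
Why: Standard O-acetylation of phenols under nucleophilic catalysis; both hydroxyls are unhindered enough to react fully, and the diacetate is no longer oxidisable by a quinone.

Step 3
Reactants: 5 5-allyl-3-methoxy-1,2-phenylene diacetate; 6 stearic acid
Product: 7 (E)-3-(3,4-diacetoxy-5-methoxyphenyl)allyl stearate
Conditions: Pd(OAc)2 (10 mol %), 1,2-bis(phenylsulfinyl)ethane (10 mol %), 1,4-benzoquinone (2 equiv), iPr2NEt (0.7 equiv), 6 (1.5 equiv), CH2Cl2, 45 °C, 72 h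
Reagents that add atoms: none
Why: This is a catalytic allylic C–H acyloxylation, the closest known reaction type being the divalent palladium/bis-sulfoxide linear allylic C–H esterification of terminal olefins with carboxylic acids; the same catalyst type is known to form 1-aryl-π-allyl complexes from allylarenes. The sulfoxide-bound divalent palladium carboxylate coordinates the terminal alkene of 5 and cleaves the Cα–H bond, which is both allylic and benzylic, to give a 1-aryl-π-allylpalladium carboxylate. Benzoquinone binds to this complex and makes the allyl fragment electrophilic enough for stearate, held as its ammonium salt by iPr2NEt, to attack. Attack at the unsubstituted terminus Cγ gives the ester whose alkene is conjugated with ring A, whereas attack at Cα would give a non-conjugated benzylic ester, so sterics and conjugation both favour the linear product, and the syn 1-aryl allyl complex translates into the E alkene. Zerovalent palladium is returned to the divalent state by benzoquinone and acid, leaving hydroquinone. No ring closes and no stereocentre forms; the step needs linear over branched attack, E over Z geometry, C–H cleavage over Wacker-type oxypalladation, and stearate over the acetate brought in by the catalyst, the last being secured by the large molar excess of 6 over Pd(OAc)2. The aryl acetates should survive because the medium is a carboxylic acid/carboxylate buffer containing neither free amine nor phenoxide.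

Step 4
Reactants: 7 (E)-3-(3,4-diacetoxy-5-methoxyphenyl)allyl stearate
Product: 8 3-(3,4-diacetoxy-5-methoxyphenyl)propyl stearate
Conditions: 2-nitrobenzenesulfonohydrazide (excess, in portions), Et3N, CH2Cl2, rt, argon
Reagents that add atoms: none
Why: Diimide reduction: HN=NH, released from the sulfonyl hydrazide by base, transfers two hydrogens to the C=C bond through a cyclic six-membered transition state with loss of N2. No metal surface and no ionisation are involved, so the allylic C–O bond that palladium on carbon would hydrogenolyse, the aryl acetates and the stearate should all remain.

Step 5
Reactants: 8 3-(3,4-diacetoxy-5-methoxyphenyl)propyl stearate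
Product: 9 3-(3,4-dihydroxy-5-methoxyphenyl)propyl stearate
Conditions: N2H4·H2O (2.5 equiv), THF, 0 °C, argon; then cold dilute HCl
Reagents that add atoms: none
Why: Chemoselective hydrazinolysis (aminolysis) of aryl esters: aryloxide is a far better leaving group than alkoxide, so the two aryl acetates should be cleaved at 0 °C much faster than the primary alkyl stearate. The reducing medium and the acidic quench protect the freed catechol from autoxidation.

## Compound list

1 | methoxyeugenol (4-allyl-2,6-dimethoxyphenol) | C=CCc1cc(OC)c(O)c(OC)c1 | starting material
2 | dichloroaluminium 4-allyl-2,6-dimethoxyphenoxide | C=CCc1cc(OC)c(O[Al](Cl)Cl)c(OC)c1 | intermediate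
3 | 6-allyl-2-chloro-4-methoxy-1,3,2-benzodioxaluminole (chloroaluminium catecholate of 4) | C=CCc1cc(OC)c2O[Al](Cl)Oc2c1 | intermediate
4 | 5-allyl-3-methoxybenzene-1,2-diol | C=CCc1cc(O)c(O)c(OC)c1 | intermediate
5 | 5-allyl-3-methoxy-1,2-phenylene diacetate | C=CCc1cc(OC)c(OC(C)=O)c(OC(C)=O)c1 | intermediate
6 | stearic acid (octadecanoic acid) | CCCCCCCCCCCCCCCCCC(=O)O | starting material
7 | (E)-3-(3,4-diacetoxy-5-methoxyphenyl)allyl stearate | CCCCCCCCCCCCCCCCCC(=O)OC/C=C/c1cc(OC)c(OC(C)=O)c(OC(C)=O)c1 | intermediate
8 | 3-(3,4-diacetoxy-5-methoxyphenyl)propyl stearate | CCCCCCCCCCCCCCCCCC(=O)OCCCc1cc(OC)c(OC(C)=O)c(OC(C)=O)c1 | intermediate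
9 | 3-(3,4-dihydroxy-5-methoxyphenyl)propyl stearate (CNP0209578.0) | CCCCCCCCCCCCCCCCCC(=O)OCCCc1cc(O)c(O)c(OC)c1 | target

## Step count and risk

Total step count: 5. Longest linear sequence: 5 steps (1 to 9); 6 enters at step 3.

**Step 3 (key step).**
- What may go wrong: a palladium hydride may move the terminal double bond of 5 into conjugation before C–H cleavage, which takes the substrate out of the productive π-allyl pathway. The π-allyl complex may also be captured by acetate from the catalyst instead of stearate. Loss of an aryl acetate followed by oxidation of the freed phenol by the quinone is a third risk.
- Fallback, from 5 back to 7: the Cγ–O bond is made by radical halogenation and substitution instead. Wohl–Ziegler bromination of 5 (N-bromosuccinimide, AIBN, PhCF3, reflux) should give, through the delocalised 1-arylallyl radical, the conjugated bromide (E)-5-(3-bromoprop-1-en-1-yl)-3-methoxy-1,2-phenylene diacetate F1. Displacement of its bromide by the caesium salt of 6 (6, Cs2CO3, DMF, rt) should give 7, and the route continues unchanged.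

**Step 1.**
- What may go wrong: the second methyl ether may be cleaved if aluminium is in excess, or conversion may stall if it is deficient. The Lewis acid may cause migration or hydrochlorination of the allyl double bond. The catechol may oxidise in air during work-up.
- Fallback, from 1 back to 4: the demethylation is made oxidative. 2-Iodoxybenzoic acid in DMF at 0 °C should transfer oxygen to a methoxy-bearing ortho carbon of the phenol and expel methanol, giving 5-allyl-3-methoxycyclohexa-3,5-diene-1,2-dione F2. This is reduced in the same flask with aqueous Na2S2O4 to 4.

**Step 5.**
- What may go wrong: the stearate may undergo hydrazinolysis on long or warm exposure. The catechol may autoxidise while it is present as its anion. Deacetylation may be incomplete.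
- Fallback, from 8 back to 9: selective deprotection is replaced by selective acylation. HCl in methanol at 40 °C should remove all three ester groups under conditions in which a catechol is stable, giving the triol 5-(3-hydroxypropyl)-3-methoxybenzene-1,2-diol F3. Immobilised Candida antarctica lipase B with 6 and molecular sieves in 2-methylbutan-2-ol at 50 °C should then esterify only the primary aliphatic hydroxyl and give 9.

**Step 4.**
- What may go wrong: reduction may be incomplete, because diimide disproportionates faster than it adds to a conjugated, 1,2-disubstituted alkene. Slow acyl transfer from the aryl acetates to the hydrazide is also possible.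
- Fallback, from 7 to 8: homogeneous hydrogenation with H2 (1–3 atm) and RhCl(PPh3)3 in toluene at rt. This catalyst adds hydrogen through a rhodium dihydride and forms no π-allyl species, so it should leave the allylic ester intact. No new compound arises.

## Further compounds

F1 | step 3 | (E)-5-(3-bromoprop-1-en-1-yl)-3-methoxy-1,2-phenylene diacetate | BrC/C=C/c1cc(OC)c(OC(C)=O)c(OC(C)=O)c1
F2 | step 1 | 5-allyl-3-methoxycyclohexa-3,5-diene-1,2-dione | C=CCC1=CC(=O)C(=O)C(OC)=C1
F3 | step 5 | 5-(3-hydroxypropyl)-3-methoxybenzene-1,2-diol | OCCCc1cc(O)c(O)c(OC)c1
F0 | step 4 | none | none
A1 | alternative 1 | 1,2-bis(benzyloxy)-5-bromo-3-methoxybenzene | COc1cc(Br)cc(OCc2ccccc2)c1OCc1ccccc1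
A2 | alternative 1 | 3-bromopropyl stearate | CCCCCCCCCCCCCCCCCC(=O)OCCCBr
A3 | alternative 1 | 3-[3,4-bis(benzyloxy)-5-methoxyphenyl]propyl stearate | CCCCCCCCCCCCCCCCCC(=O)OCCCc1cc(OC)c(OCc2ccccc2)c(OCc2ccccc2)c1
A4 | alternative 2 | 3-(4-hydroxy-3-methoxyphenyl)propyl stearate | CCCCCCCCCCCCCCCCCC(=O)OCCCc1ccc(O)c(OC)c1
A5 | alternative 2 | 3-(5-methoxy-3,4-dioxocyclohexa-1,5-dien-1-yl)propyl stearate | CCCCCCCCCCCCCCCCCC(=O)OCCCC1=CC(=O)C(=O)C(OC)=C1
A6 | alternative 3 | 3,4-bis(tert-butyldimethylsilyloxy)-5-methoxystyrene | C=Cc1cc(OC)c(O[Si](C)(C)C(C)(C)C)c(O[Si](C)(C)C(C)(C)C)c1
A7 | alternative 3 | allyl stearate | CCCCCCCCCCCCCCCCCC(=O)OCC=C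
A8 | alternative 3 | (E)-3-[3,4-bis(tert-butyldimethylsilyloxy)-5-methoxyphenyl]allyl stearate | CCCCCCCCCCCCCCCCCC(=O)OC/C=C/c1cc(OC)c(O[Si](C)(C)C(C)(C)C)c(O[Si](C)(C)C(C)(C)C)c1
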